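## Retrosynthetic overview

- Last step: one global removal of seven allyl groups (five aryl ethers, two esters) with zerovalent palladium, which leaves the cinnamate C=C untouched.
- Cinnamate C=C: Horner–Wadsworth–Emmons union of an aryl aldehyde (the aryloxy-hydroxy-acid half) with the phosphonoacetate of the (R)-aryl-lactate half (chiral pool).
- Key C–C bond, C2–C3 of the 2-aryloxy-3-hydroxy acid: intermolecular, auxiliary-controlled anti-aldol of an N-(aryloxyacetyl)oxazolidinone with 3,4-bis(allyloxy)benzaldehyde.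
- Aryl ether O–CH2 bond: regioselective 4-O-alkylation of 3,4-dihydroxybenzaldehyde with tert-butyl bromoacetate.
- Rings: no ring of the target is built; the three benzene rings are bought intact, and only temporary rings (oxazolidinone auxiliary, dioxolane acetal) are put on and taken off.

Assumption: the SMILES is read as (2R,3R) (anti) in the aryloxy-hydroxy acid and (R) in the lactate unit, and sodium (2R)-3-(3,4-dihydroxyphenyl)-2-hydroxypropanoate (C9H9NaO5, the commercial salt of natural (R)-3-(3,4-dihydroxyphenyl)lactic acid) is taken as a cheap bulk chiral-pool chemical.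

## Route

Step 1
Reactants: 1 3,4-dihydroxybenzaldehyde; 2 tert-butyl bromoacetate
Product: 3 tert-butyl 2-(4-formyl-2-hydroxyphenoxy)acetate
Conditions: NaHCO3 (1.5 equiv), NaI (0.2 equiv), DMF, 40 °C, 20 h
Reagents that add atoms: 2 tert-butyl bromoacetate, CC(C)(C)OC(=O)CBr
Why: Williamson ether synthesis in which the weak base ionises only the more acidic 4-OH (para to the formyl group), so alkylation occurs at O-4, and the tert-butyl ester cannot lactonise onto the neighbouring free phenol.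

Step 2
Reactants: 3 tert-butyl 2-(4-formyl-2-hydroxyphenoxy)acetate; 4 allyl bromide
Product: 5 tert-butyl 2-[2-(allyloxy)-4-formylphenoxy]acetate
Conditions: K2CO3 (1.5 equiv), allyl bromide (1.3 equiv), DMF, rt, 12 h
Reagents that add atoms: 4 allyl bromide, C=CCBr
Why: Williamson etherification of the one remaining phenol; nothing else in the molecule is alkylated by carbonate.

Step 3
Reactants: 5 tert-butyl 2-[2-(allyloxy)-4-formylphenoxy]acetate
Product: 6 2-[2-(allyloxy)-4-formylphenoxy]acetic acid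
Conditions: CF3CO2H/CH2Cl2 (1:2), rt, 3 h; toluene co-evaporation
Reagents that add atoms: none
Why: Acid-mediated tert-butyl ester cleavage (loss of isobutene), to which the aryl aldehyde and the allyl aryl ether are inert.

Step 4
Reactants: 6 2-[2-(allyloxy)-4-formylphenoxy]acetic acid; 7 pivaloyl chloride; 8 (4S)-4-benzyl-1,3-oxazolidin-2-one
Product: 10 (4S)-4-benzyl-3-{2-[2-(allyloxy)-4-formylphenoxy]acetyl}-1,3-oxazolidin-2-one, via mixed pivalic anhydride 9 (not isolated)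
Conditions: pivaloyl chloride (1.05 equiv), Et3N (2.5 equiv), THF, −20 °C, 1 h; then LiCl (1.1 equiv), 8 (1.0 equiv), −20 °C → rt
Reagents that add atoms: 8 (4S)-4-benzyl-1,3-oxazolidin-2-one, O=C1N[C@@H](Cc2ccccc2)CO1
Why: N-acylation through the mixed anhydride (LiCl/Et3N variant), in which the unhindered aryloxyacetyl carbonyl is attacked and no strong base or nucleophile touches the aldehyde.

Step 5
Reactants: 10 (4S)-4-benzyl-3-{2-[2-(allyloxy)-4-formylphenoxy]acetyl}-1,3-oxazolidin-2-one; 11 1,2-bis(trimethylsilyloxy)ethane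
Product: 12 (4S)-4-benzyl-3-{2-[2-(allyloxy)-4-(1,3-dioxolan-2-yl)phenoxy]acetyl}-1,3-oxazolidin-2-one
Conditions: 11 (1.5 equiv), Me3SiOTf (5 mol%), CH2Cl2, −78 → −20 °C; pyridine quench
Reagents that add atoms: 11 1,2-bis(trimethylsilyloxy)ethane, C[Si](C)(C)OCCO[Si](C)(C)C
Why: Noyori acetalisation masks the aldehyde under aprotic, low-temperature conditions that spare the imide, so the imide cannot condense with its own aldehyde in the aldol step.

Step 6
Reactants: 1 3,4-dihydroxybenzaldehyde; 4 allyl bromide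
Product: 13 3,4-bis(allyloxy)benzaldehyde
Conditions: K2CO3 (3 equiv), allyl bromide (2.5 equiv), DMF, 60 °C, 6 h
Reagents that add atoms: 4 allyl bromide, C=CCBr
Why: Exhaustive Williamson etherification of both phenols.

Step 7
Reactants: 12 (4S)-4-benzyl-3-{2-[2-(allyloxy)-4-(1,3-dioxolan-2-yl)phenoxy]acetyl}-1,3-oxazolidin-2-one; 13 3,4-bis(allyloxy)benzaldehyde; 14 chlorotrimethylsilane
Product: 16 (4S)-4-benzyl-3-{(2R,3R)-2-[2-(allyloxy)-4-(1,3-dioxolan-2-yl)phenoxy]-3-[3,4-bis(allyloxy)phenyl]-3-hydroxypropanoyl}-1,3-oxazolidin-2-one, via trimethylsilyl ether 15 (not isolated)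
Conditions: MgCl2 (20 mol%), Et3N (2 equiv), Me3SiCl (1.5 equiv), 13 (1.2 equiv), EtOAc, 23 °C, 24 h; then Bu4NF/AcOH (1:1), THF, 0 °C; chromatography to a single diastereomer
Reagents that add atoms: none
Why: Evans MgCl2-catalysed direct anti-aldol: soft enolisation gives the magnesium-chelated Z-enolate of the (S)-benzyl imide, the aryl aldehyde adds to the face away from the benzyl group through a boat-like transition state (C2 = R, anti relationship, hence 2R,3R), and silylation of the aldolate makes the addition irreversible.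

Step 8
Reactants: 16 (4S)-4-benzyl-3-{(2R,3R)-2-[2-(allyloxy)-4-(1,3-dioxolan-2-yl)phenoxy]-3-[3,4-bis(allyloxy)phenyl]-3-hydroxypropanoyl}-1,3-oxazolidin-2-one
Product: 18 (2R,3R)-2-[2-(allyloxy)-4-(1,3-dioxolan-2-yl)phenoxy]-3-[3,4-bis(allyloxy)phenyl]-3-hydroxypropanoic acid, via peroxy acid 17 (not isolated)
Conditions: LiOH·H2O (2 equiv), 30% H2O2 (4 equiv), THF/H2O (3:1), 0 °C, 1 h; then aq. Na2SO3, 0 °C; extract auxiliary; cold 1 M HCl to pH 4, EtOAc
Reagents that add atoms: hydrogen peroxide, OO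
Why: Hydroperoxide cleavage of the Evans imide: the small, strongly nucleophilic HOO– attacks the exocyclic carbonyl, sulfite reduces the peroxy acid, and the cold, brief basic conditions leave both stereocentres, the dioxolane and the allyl ethers untouched.

Step 9
Reactants: 18 (2R,3R)-2-[2-(allyloxy)-4-(1,3-dioxolan-2-yl)phenoxy]-3-[3,4-bis(allyloxy)phenyl]-3-hydroxypropanoic acid; 4 allyl bromide
Product: 19 allyl (2R,3R)-2-[2-(allyloxy)-4-(1,3-dioxolan-2-yl)phenoxy]-3-[3,4-bis(allyloxy)phenyl]-3-hydroxypropanoate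
Conditions: KHCO3 (2 equiv), allyl bromide (1.5 equiv), DMF, rt, 12 h
Reagents that add atoms: 4 allyl bromide, C=CCBr
Why: SN2 O-alkylation of the carboxylate; the weak base does not deprotonate the secondary alcohol or the α-carbon.

Step 10
Reactants: 19 allyl (2R,3R)-2-[2-(allyloxy)-4-(1,3-dioxolan-2-yl)phenoxy]-3-[3,4-bis(allyloxy)phenyl]-3-hydroxypropanoate
Product: 20 allyl (2R,3R)-2-[2-(allyloxy)-4-formylphenoxy]-3-[3,4-bis(allyloxy)phenyl]-3-hydroxypropanoate
Conditions: 1 M HCl/THF (1:5), rt, 2 h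
Reagents that add atoms: water, O
Why: Acid-catalysed acetal hydrolysis of an electron-rich aryl dioxolane, under acid too dilute to ionise the benzylic alcohol or hydrolyse the esters.

Step 11
Reactants: 21 sodium (2R)-3-(3,4-dihydroxyphenyl)-2-hydroxypropanoate; 4 allyl bromide
Product: 22 allyl (2R)-3-[3,4-bis(allyloxy)phenyl]-2-hydroxypropanoate
Conditions: K2CO3 (2.5 equiv), allyl bromide (3.5 equiv), degassed DMF, rt → 40 °C, 16 h
Reagents that add atoms: 4 allyl bromide, C=CCBr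
Why: Carboxylate and phenoxide O-alkylation (Williamson); the secondary alcohol is not ionised by carbonate and the (R)-centre, taken from the chiral pool, is not touched.

Step 12
Reactants: 22 allyl (2R)-3-[3,4-bis(allyloxy)phenyl]-2-hydroxypropanoate; 23 2-(diethoxyphosphoryl)acetic acid
Product: 24 allyl (2R)-3-[3,4-bis(allyloxy)phenyl]-2-{[2-(diethoxyphosphoryl)acetyl]oxy}propanoate
Conditions: DCC (1.2 equiv), 4-(dimethylamino)pyridine (10 mol%), CH2Cl2, 0 °C → rt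
Reagents that add atoms: 23 2-(diethoxyphosphoryl)acetic acid, CCOP(=O)(CC(=O)O)OCC
Why: Steglich esterification acylates the alcohol oxygen, so the C–O bond at the stereocentre is retained.

Step 13
Reactants: 20 allyl (2R,3R)-2-[2-(allyloxy)-4-formylphenoxy]-3-[3,4-bis(allyloxy)phenyl]-3-hydroxypropanoate; 24 allyl (2R)-3-[3,4-bis(allyloxy)phenyl]-2-{[2-(diethoxyphosphoryl)acetyl]oxy}propanoate
Product: 25 allyl (2R)-2-{[(2E)-3-(3-(allyloxy)-4-{[(1R,2R)-1-[(allyloxy)carbonyl]-2-[3,4-bis(allyloxy)phenyl]-2-hydroxyethyl]oxy}phenyl)prop-2-enoyl]oxy}-3-[3,4-bis(allyloxy)phenyl]propanoate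
Conditions: 24 (1.15 equiv), LiCl (1.5 equiv), DBU (1.1 equiv), MeCN, 0 °C → rt
Reagents that add atoms: none
Why: Horner–Wadsworth–Emmons olefination under Masamune–Roush conditions: only the lithium-chelated phosphonate is acidic enough for the amidine base, the (E)-cinnamate forms under thermodynamic control, and the β-hydroxy ester and both α-stereocentres are spared.

Step 14
Reactants: 25 allyl (2R)-2-{[(2E)-3-(3-(allyloxy)-4-{[(1R,2R)-1-[(allyloxy)carbonyl]-2-[3,4-bis(allyloxy)phenyl]-2-hydroxyethyl]oxy}phenyl)prop-2-enoyl]oxy}-3-[3,4-bis(allyloxy)phenyl]propanoate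
Product: 26 (2R)-2-{[(2E)-3-(4-{[(1R,2R)-1-carboxy-2-(3,4-dihydroxyphenyl)-2-hydroxyethyl]oxy}-3-hydroxyphenyl)prop-2-enoyl]oxy}-3-(3,4-dihydroxyphenyl)propanoic acid
Conditions: Pd(PPh3)4 (10 mol%), morpholine (20 equiv), degassed THF, rt, dark; then 1 M HCl, reversed-phase chromatography
Reagents that add atoms: none
Why: Tsuji–Trost deallylation: zerovalent palladium ionises the five aryl allyl ethers and two allyl esters to π-allyl complexes that morpholine traps, a hydrogen-free method that leaves the cinnamate C=C, the benzylic alcohol and the ester link intact.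

## Compound list

1 | 3,4-dihydroxybenzaldehyde | O=Cc1ccc(O)c(O)c1 | starting material
2 | tert-butyl bromoacetate | CC(C)(C)OC(=O)CBr | starting material
3 | tert-butyl 2-(4-formyl-2-hydroxyphenoxy)acetate | CC(C)(C)OC(=O)COc1ccc(C=O)cc1O | intermediate
4 | allyl bromide (3-bromoprop-1-ene) | C=CCBr | starting material
5 | tert-butyl 2-[2-(allyloxy)-4-formylphenoxy]acetate | CC(C)(C)OC(=O)COc1ccc(C=O)cc1OCC=C | intermediate
6 | 2-[2-(allyloxy)-4-formylphenoxy]acetic acid | OC(=O)COc1ccc(C=O)cc1OCC=C | intermediate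
7 | pivaloyl chloride | CC(C)(C)C(Cl)=O | starting material
8 | (4S)-4-benzyl-1,3-oxazolidin-2-one | O=C1N[C@@H](Cc2ccccc2)CO1 | starting material
9 | 2-[2-(allyloxy)-4-formylphenoxy]acetic pivalic anhydride | CC(C)(C)C(=O)OC(=O)COc1ccc(C=O)cc1OCC=C | intermediate
10 | (4S)-4-benzyl-3-{2-[2-(allyloxy)-4-formylphenoxy]acetyl}-1,3-oxazolidin-2-one | C=CCOc1cc(C=O)ccc1OCC(=O)N1[C@@H](Cc2ccccc2)COC1=O | intermediate
11 | 1,2-bis(trimethylsilyloxy)ethane | C[Si](C)(C)OCCO[Si](C)(C)C | starting material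
12 | (4S)-4-benzyl-3-{2-[2-(allyloxy)-4-(1,3-dioxolan-2-yl)phenoxy]acetyl}-1,3-oxazolidin-2-one | C=CCOc1cc(C2OCCO2)ccc1OCC(=O)N1[C@@H](Cc2ccccc2)COC1=O | intermediate
13 | 3,4-bis(allyloxy)benzaldehyde | C=CCOc1ccc(C=O)cc1OCC=C | intermediate
14 | chlorotrimethylsilane | C[Si](C)(C)Cl | starting material
15 | (4S)-4-benzyl-3-{(2R,3R)-2-[2-(allyloxy)-4-(1,3-dioxolan-2-yl)phenoxy]-3-[3,4-bis(allyloxy)phenyl]-3-[(trimethylsilyl)oxy]propanoyl}-1,3-oxazolidin-2-one | C=CCOc1cc(C2OCCO2)ccc1O[C@@H](C(=O)N1[C@@H](Cc2ccccc2)COC1=O)[C@H](O[Si](C)(C)C)c1ccc(OCC=C)c(OCC=C)c1 | intermediate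
16 | (4S)-4-benzyl-3-{(2R,3R)-2-[2-(allyloxy)-4-(1,3-dioxolan-2-yl)phenoxy]-3-[3,4-bis(allyloxy)phenyl]-3-hydroxypropanoyl}-1,3-oxazolidin-2-one | C=CCOc1cc(C2OCCO2)ccc1O[C@@H](C(=O)N1[C@@H](Cc2ccccc2)COC1=O)[C@H](O)c1ccc(OCC=C)c(OCC=C)c1 | intermediate
17 | (2R,3R)-2-[2-(allyloxy)-4-(1,3-dioxolan-2-yl)phenoxy]-3-[3,4-bis(allyloxy)phenyl]-3-hydroxypropaneperoxoic acid | C=CCOc1cc(C2OCCO2)ccc1O[C@@H](C(=O)OO)[C@H](O)c1ccc(OCC=C)c(OCC=C)c1 | intermediate
18 | (2R,3R)-2-[2-(allyloxy)-4-(1,3-dioxolan-2-yl)phenoxy]-3-[3,4-bis(allyloxy)phenyl]-3-hydroxypropanoic acid | C=CCOc1cc(C2OCCO2)ccc1O[C@@H](C(O)=O)[C@H](O)c1ccc(OCC=C)c(OCC=C)c1 | intermediate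
19 | allyl (2R,3R)-2-[2-(allyloxy)-4-(1,3-dioxolan-2-yl)phenoxy]-3-[3,4-bis(allyloxy)phenyl]-3-hydroxypropanoate | C=CCOc1cc(C2OCCO2)ccc1O[C@@H](C(=O)OCC=C)[C@H](O)c1ccc(OCC=C)c(OCC=C)c1 | intermediate
20 | allyl (2R,3R)-2-[2-(allyloxy)-4-formylphenoxy]-3-[3,4-bis(allyloxy)phenyl]-3-hydroxypropanoate | C=CCOc1cc(C=O)ccc1O[C@@H](C(=O)OCC=C)[C@H](O)c1ccc(OCC=C)c(OCC=C)c1 | intermediate
21 | sodium (2R)-3-(3,4-dihydroxyphenyl)-2-hydroxypropanoate | [Na+].[O-]C(=O)[C@H](O)Cc1ccc(O)c(O)c1 | starting material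
22 | allyl (2R)-3-[3,4-bis(allyloxy)phenyl]-2-hydroxypropanoate | C=CCOC(=O)[C@H](O)Cc1ccc(OCC=C)c(OCC=C)c1 | intermediate
23 | 2-(diethoxyphosphoryl)acetic acid | CCOP(=O)(CC(=O)O)OCC | starting material
24 | allyl (2R)-3-[3,4-bis(allyloxy)phenyl]-2-{[2-(diethoxyphosphoryl)acetyl]oxy}propanoate | C=CCOC(=O)[C@H](OC(=O)CP(=O)(OCC)OCC)Cc1ccc(OCC=C)c(OCC=C)c1 | intermediate
25 | allyl (2R)-2-{[(2E)-3-(3-(allyloxy)-4-{[(1R,2R)-1-[(allyloxy)carbonyl]-2-[3,4-bis(allyloxy)phenyl]-2-hydroxyethyl]oxy}phenyl)prop-2-enoyl]oxy}-3-[3,4-bis(allyloxy)phenyl]propanoate | C=CCOC(=O)[C@H](OC(=O)/C=C/c1ccc(O[C@@H](C(=O)OCC=C)[C@H](O)c2ccc(OCC=C)c(OCC=C)c2)c(OCC=C)c1)Cc1ccc(OCC=C)c(OCC=C)c1 | intermediate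
26 | (2R)-2-{[(2E)-3-(4-{[(1R,2R)-1-carboxy-2-(3,4-dihydroxyphenyl)-2-hydroxyethyl]oxy}-3-hydroxyphenyl)prop-2-enoyl]oxy}-3-(3,4-dihydroxyphenyl)propanoic acid (CNP0159428.1) | O=C(/C=C/c1ccc(O[C@@H](C(=O)O)[C@H](O)c2ccc(O)c(O)c2)c(O)c1)O[C@H](Cc1ccc(O)c(O)c1)C(=O)O | target

## Step count and risks

Total steps: 14. Longest linear sequence: 11 steps (steps 1, 2, 3, 4, 5, 7, 8, 9, 10, 13, 14); steps 6 and 11–12 are side branches.

**Step 7 (anti-aldol).** The MgCl2 anti-aldol is best established for simple N-acyl imides, so conversion and anti/syn ratio with an α-aryloxy imide and an electron-rich aldehyde are uncertain. The fallback sets out from 8, 13 and 1 and comes back at 20; it keeps an aldol as the C–C bond-forming step but brings in the aryl ether afterwards with inversion.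
- 8 is acylated (pivaloyl chloride, Et3N, LiCl) with commercial 2-[(4-methoxybenzyl)oxy]acetic acid to give (4S)-4-benzyl-3-{2-[(4-methoxybenzyl)oxy]acetyl}-1,3-oxazolidin-2-one F1.
- Its dibutylboron Z-enolate (Bu2BOTf, iPr2NEt, CH2Cl2, −78 °C) adds to 13 through a closed chair transition state to give the Evans syn adduct (4S)-4-benzyl-3-{(2S,3R)-3-[3,4-bis(allyloxy)phenyl]-3-hydroxy-2-[(4-methoxybenzyl)oxy]propanoyl}-1,3-oxazolidin-2-one F2.
- t-BuMe2SiOTf/2,6-lutidine gives the silyl ether (4S)-4-benzyl-3-{(2S,3R)-3-[3,4-bis(allyloxy)phenyl]-3-[(tert-butyldimethylsilyl)oxy]-2-[(4-methoxybenzyl)oxy]propanoyl}-1,3-oxazolidin-2-one F3.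
- Allyl alcohol/MeMgBr at 0 °C exchanges the auxiliary for the ester, giving allyl (2S,3R)-3-[3,4-bis(allyloxy)phenyl]-3-[(tert-butyldimethylsilyl)oxy]-2-[(4-methoxybenzyl)oxy]propanoate F4.
- DDQ (CH2Cl2/pH 7 buffer, 0 °C) removes the 4-methoxybenzyl group to give allyl (2S,3R)-3-[3,4-bis(allyloxy)phenyl]-3-[(tert-butyldimethylsilyl)oxy]-2-hydroxypropanoate F5.
- The phenol 3-(allyloxy)-4-hydroxybenzaldehyde F6 is made from 1 through its dianion (NaH, 2.2 equiv, DMSO) and one equivalent of 4.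
- Mitsunobu etherification of F5 with F6 (PPh3, diisopropyl azodicarboxylate, toluene, 0 °C → rt) inverts C2 and gives allyl (2R,3R)-2-[2-(allyloxy)-4-formylphenoxy]-3-[3,4-bis(allyloxy)phenyl]-3-[(tert-butyldimethylsilyl)oxy]propanoate F7.
- HF·pyridine in THF removes the silyl group and delivers 20.

**Step 13 (olefination).** The aldehyde is deactivated by its para-alkoxy group, and the β-hydroxy α-aryloxy ester of 20 could suffer retro-aldol cleavage or C2 epimerisation if the base is not consumed cleanly by the phosphonate. The fallback sets out from 22 and comes back at 25 (with 20); it replaces the base-mediated phosphonate coupling by a base-free Wittig reaction of an isolated ylide.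
- 22 is acylated with bromoacetyl bromide/pyridine (CH2Cl2, 0 °C) to allyl (2R)-3-[3,4-bis(allyloxy)phenyl]-2-[(2-bromoacetyl)oxy]propanoate F8.
- PPh3 in toluene gives {2-[((2R)-1-(allyloxy)-3-[3,4-bis(allyloxy)phenyl]-1-oxopropan-2-yl)oxy]-2-oxoethyl}triphenylphosphonium bromide F9.
- Brief shaking with cold aqueous Na2CO3/CH2Cl2 gives the stabilised ylide allyl (2R)-3-[3,4-bis(allyloxy)phenyl]-2-{[2-(triphenyl-λ5-phosphanylidene)acetyl]oxy}propanoate F10.
- F10 is heated with 20 in toluene at 60 °C with no added base to give 25.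

**Step 14 (global deallylation).** Seven allyl groups must come off a molecule whose product is an air-sensitive polyphenol with a benzylic alcohol; incomplete cleavage of the aryl ethers, C-allylation of the liberated catechols or amine-induced side reactions are possible. The fallback sets out from 25 and comes back at 26 in two stages that use different chemistry for esters and ethers.
- Pd(PPh3)4 (3 mol%) with pyrrolidine (2.2 equiv) in CH2Cl2 at 0 °C for a short time removes only the two allyl esters and gives the stable, purifiable diacid (2R)-2-{[(2E)-3-(3-(allyloxy)-4-{[(1R,2R)-2-[3,4-bis(allyloxy)phenyl]-1-carboxy-2-hydroxyethyl]oxy}phenyl)prop-2-enoyl]oxy}-3-[3,4-bis(allyloxy)phenyl]propanoic acid F11.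
- The five aryl allyl ethers of F11 are then cleaved without any amine by [CpRu(MeCN)3]PF6/quinoline-2-carboxylic acid (5 mol%) in degassed MeOH at 30 °C, which transfers the allyl groups to the solvent, to give 26.

## Further compounds

F1 | step 7 | (4S)-4-benzyl-3-{2-[(4-methoxybenzyl)oxy]acetyl}-1,3-oxazolidin-2-one | COc1ccc(COCC(=O)N2[C@@H](Cc3ccccc3)COC2=O)cc1
F2 | step 7 | (4S)-4-benzyl-3-{(2S,3R)-3-[3,4-bis(allyloxy)phenyl]-3-hydroxy-2-[(4-methoxybenzyl)oxy]propanoyl}-1,3-oxazolidin-2-one | COc1ccc(CO[C@H](C(=O)N2[C@@H](Cc3ccccc3)COC2=O)[C@H](O)c2ccc(OCC=C)c(OCC=C)c2)cc1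
F3 | step 7 | (4S)-4-benzyl-3-{(2S,3R)-3-[3,4-bis(allyloxy)phenyl]-3-[(tert-butyldimethylsilyl)oxy]-2-[(4-methoxybenzyl)oxy]propanoyl}-1,3-oxazolidin-2-one | COc1ccc(CO[C@H](C(=O)N2[C@@H](Cc3ccccc3)COC2=O)[C@H](O[Si](C)(C)C(C)(C)C)c2ccc(OCC=C)c(OCC=C)c2)cc1
F4 | step 7 | allyl (2S,3R)-3-[3,4-bis(allyloxy)phenyl]-3-[(tert-butyldimethylsilyl)oxy]-2-[(4-methoxybenzyl)oxy]propanoate | COc1ccc(CO[C@H](C(=O)OCC=C)[C@H](O[Si](C)(C)C(C)(C)C)c2ccc(OCC=C)c(OCC=C)c2)cc1
F5 | step 7 | allyl (2S,3R)-3-[3,4-bis(allyloxy)phenyl]-3-[(tert-butyldimethylsilyl)oxy]-2-hydroxypropanoate | O[C@H](C(=O)OCC=C)[C@H](O[Si](C)(C)C(C)(C)C)c1ccc(OCC=C)c(OCC=C)c1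
F6 | step 7 | 3-(allyloxy)-4-hydroxybenzaldehyde | C=CCOc1cc(C=O)ccc1O
F7 | step 7 | allyl (2R,3R)-2-[2-(allyloxy)-4-formylphenoxy]-3-[3,4-bis(allyloxy)phenyl]-3-[(tert-butyldimethylsilyl)oxy]propanoate | C=CCOc1cc(C=O)ccc1O[C@@H](C(=O)OCC=C)[C@H](O[Si](C)(C)C(C)(C)C)c1ccc(OCC=C)c(OCC=C)c1
F8 | step 13 | allyl (2R)-3-[3,4-bis(allyloxy)phenyl]-2-[(2-bromoacetyl)oxy]propanoate | C=CCOC(=O)[C@H](OC(=O)CBr)Cc1ccc(OCC=C)c(OCC=C)c1
F9 | step 13 | {2-[((2R)-1-(allyloxy)-3-[3,4-bis(allyloxy)phenyl]-1-oxopropan-2-yl)oxy]-2-oxoethyl}triphenylphosphonium bromide | C=CCOC(=O)[C@H](OC(=O)C[P+](c1ccccc1)(c1ccccc1)c1ccccc1)Cc1ccc(OCC=C)c(OCC=C)c1.[Br-]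
F10 | step 13 | allyl (2R)-3-[3,4-bis(allyloxy)phenyl]-2-{[2-(triphenyl-λ5-phosphanylidene)acetyl]oxy}propanoate | C=CCOC(=O)[C@H](OC(=O)C=P(c1ccccc1)(c1ccccc1)c1ccccc1)Cc1ccc(OCC=C)c(OCC=C)c1
F11 | step 14 | (2R)-2-{[(2E)-3-(3-(allyloxy)-4-{[(1R,2R)-2-[3,4-bis(allyloxy)phenyl]-1-carboxy-2-hydroxyethyl]oxy}phenyl)prop-2-enoyl]oxy}-3-[3,4-bis(allyloxy)phenyl]propanoic acid | OC(=O)[C@H](OC(=O)/C=C/c1ccc(O[C@@H](C(=O)O)[C@H](O)c2ccc(OCC=C)c(OCC=C)c2)c(OCC=C)c1)Cc1ccc(OCC=C)c(OCC=C)c1
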